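**Strategy.** Ring A, the methylcyclopentane (C3–C4–C5–C6–C8), is made last by a Wagner–Meerwein ring contraction. Its tetrasubstituted C2=C3 alkene, exocyclic to ring A, endocyclic to the cyclooctene ring B and methylated at C2, is the trace of a tertiary C2 cation born from a 1,2-shift. The precursor is therefore a 6-7-6-5 tetracycle in which C8 is still bonded to C2: a cyclohexyl mesylate (C3) next to the angular-methyl carbon of a cycloheptane. One solvolysis moves C8 from C2 to C3, contracting the cyclohexane to ring A and expanding the cycloheptane to ring B, and proton loss installs the alkene. Locants follow the remark below.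

Key step: step 27

Remark (locants): heavy atoms of the target are numbered 1–26 in the order of its SMILES string (compound 40; atom 18 is the oxygen; C1, C7, C12, C16 are the methyls on C2, C6, C11, C15; C21–C23 the isopropyl group on C20), and all intermediates keep these locants. Ring A = C3, C4, C5, C6, C8; ring B = C2, C3, C8, C9, C10, C11, C13, C26; ring C = C13, C14, C15, C24, C25, C26; ring D = C15, C17, C19, C20, C24. Before the rearrangement the six-membered ring C2, C3, C4, C5, C6, C8 is ring A′ and the seven-membered ring C2, C8, C9, C10, C11, C13, C26 is ring B′.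

Remark (assumption): (5S)-5-(d-menthyloxy)furan-2(5H)-one (3) is taken as purchasable, like its commoner (5R)-l-menthyloxy antipode.

Step 1
Reactants: 1 (E)-pent-2-enal
Product: 2 (1E,3E)-1-(tert-butyldimethylsilyloxy)penta-1,3-diene
Conditions: TBSOTf, Et3N, Et2O, 0 °C to rt
Reagents that add atoms: tert-butyldimethylsilyl triflate, CC(C)(C)[Si](C)(C)OS(=O)(=O)C(F)(F)F
Why: O-silylation of the enal with γ-deprotonation (vinylogous silyl enol ether formation) should give the 1-silyloxy diene, of which the (1E,3E) isomer is the one that reacts in step 2.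

Step 2
Reactants: 2 (1E,3E)-1-(tert-butyldimethylsilyloxy)penta-1,3-diene; 3 (5S)-5-(d-menthyloxy)furan-2(5H)-one
Product: 4 Diels–Alder adduct (cis-fused lactone acetal of ring A′)
Conditions: toluene, 115 °C, sealed tube
Reagents that add atoms: none
Why: Thermal Diels–Alder reaction in which the methyl-bearing diene terminus (C6) bonds to the butenolide β-carbon (C8), the lactone ring is endo and the diene attacks anti to the menthyloxy group, so C2, C3, C6 and C8 are set at once with C26, C9, O-3 and C7 all cis.

Step 3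
Reactants: 4 Diels–Alder adduct
Product: 5 dihydro adduct
Conditions: H2 (1 atm), Pd/C, EtOAc, rt
Reagents that add atoms: none
Why: Hydrogenation of the C4=C5 alkene creates no stereocenter and removes the allylic character of the C3 silyl ether before the enolate and acid steps.

Step 4
Reactants: 5 dihydro adduct
Product: 6 C2-methylated lactone acetal
Conditions: LiN(i-Pr)2, THF, −78 °C; MeI, −78 to −40 °C
Reagents that add atoms: iodomethane, CI
Why: Alkylation of the ring-fusion lactone enolate on its convex face, anti to the C3 silyloxy and C7 methyl groups, should install C1 trans to O-3 with the cis ring fusion kept.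

Step 5
Reactants: 6 C2-methylated lactone acetal
Product: 7 aldehyde Weinreb amide
Conditions: MeNH(OMe)·HCl, AlMe3, CH2Cl2, 0 °C to rt; aqueous work-up
Reagents that add atoms: N,O-dimethylhydroxylamine hydrochloride, CNOC.Cl
Why: Aluminium-amide aminolysis of the lactone (Weinreb amide formation) opens the ring, and the hemiacetal arm collapses on work-up to the C9 aldehyde with loss of menthol, no stereocenter being touched.

Step 6
Reactants: 7 aldehyde Weinreb amide
Product: 8 vinyl Weinreb amide
Conditions: Ph3PCH3Br, KN(SiMe3)2, THF, −78 to 0 °C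
Reagents that add atoms: methyltriphenylphosphonium bromide, C[P+](c1ccccc1)(c1ccccc1)c1ccccc1.[Br-]
Why: Wittig methylenation of the aldehyde, much faster than attack on the hindered amide, gives the C8 vinyl group, and the salt-free ylide at low temperature should leave C8 unepimerised.

Step 7
Reactants: 8 vinyl Weinreb amide
Product: 9 methyl ketone of ring A′
Conditions: MeLi, THF, −78 to 0 °C; aq. NH4Cl
Reagents that add atoms: methyllithium, [Li]C
Why: Weinreb ketone synthesis, the chelated tetrahedral intermediate stopping at the methyl ketone (C26, C25).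

Step 8
Reactants: 9 methyl ketone of ring A′
Product: 10 trimethylsilyl enol ether
Conditions: LiN(i-Pr)2, THF, −78 °C; TMSCl
Reagents that add atoms: chlorotrimethylsilane, C[Si](C)(C)Cl
Why: Enolisation can occur only toward the methyl group because C2 is quaternary, so O-silylation gives the terminal enol silane needed as Michael donor.

Step 9
Reactants: 11 (R)-4-(tert-butyldimethylsilyloxy)cyclopent-2-en-1-one
Product: 13 (S)-4-isopropylcyclopent-2-en-1-one, via silyloxy ketone 12 (not isolated)
Conditions: i-PrMgCl, CuBr·SMe2 (cat.), THF, −78 °C; aq. NH4Cl; then DBU, CH2Cl2, 0 °C to rt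
Reagents that add atoms: isopropylmagnesium chloride, CC(C)[Mg]Cl
Why: Copper-catalysed conjugate addition anti to the silyloxy group sets C20, and E1cB loss of silanol toward the other α-carbon transposes the enone without touching that centre.

Step 10
Reactants: 13 (S)-4-isopropylcyclopent-2-en-1-one
Product: 14 (S)-2-iodo-4-isopropylcyclopent-2-en-1-one
Conditions: I2, pyridine, CH2Cl2, rt
Reagents that add atoms: iodine, II
Why: α-Iodination of the enone by pyridine-mediated addition–iodination–elimination gives the 2-iodoenone.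

Step 11
Reactants: 14 (S)-2-iodo-4-isopropylcyclopent-2-en-1-one
Product: 15 (S)-4-isopropyl-2-methylcyclopent-2-en-1-one
Conditions: SnMe4, Pd2(dba)3 (cat.), AsPh3, CuI (cat.), NMP, 60 °C
Reagents that add atoms: tetramethylstannane, C[Sn](C)(C)C
Why: Stille coupling of the α-iodoenone installs the C16 methyl under neutral conditions that leave the γ-stereocenter C20 intact.

Step 12
Reactants: 16 4-benzyloxazolidin-2-one (the enantiomer that gives the (S) configuration at C11 of 19 in step 13, chosen by trial); 17 (E)-but-2-enoyl chloride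
Product: 18 4-benzyl-3-[(E)-but-2-enoyl]oxazolidin-2-one
Conditions: n-BuLi, THF, −78 °C; then 17
Reagents that add atoms: none
Why: N-acylation of the lithiated oxazolidinone gives the N-enoyl imide, no stereocenter being involved.

Step 13
Reactants: 18 4-benzyl-3-[(E)-but-2-enoyl]oxazolidin-2-one
Product: 19 4-benzyl-3-[(S)-3-methylpent-4-enoyl]oxazolidin-2-one
Conditions: CH2=CHMgBr, CuBr·SMe2 (cat.), THF, −78 to −20 °C
Reagents that add atoms: vinylmagnesium bromide, C=C[Mg]Br
Why: Auxiliary-controlled cuprate conjugate addition to the chelated s-cis imide occurs on the face opposite the benzyl group and, with the chosen enantiomer of the auxiliary, sets C11 as (S).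

Step 14
Reactants: 19 4-benzyl-3-[(S)-3-methylpent-4-enoyl]oxazolidin-2-one
Product: 20 (S)-3-methylpent-4-en-1-ol
Conditions: LiBH4, Et2O, MeOH (1 equiv), 0 °C
Reagents that add atoms: none
Why: Reductive cleavage of the imide gives the primary alcohol and frees the auxiliary without touching C11.

Step 15
Reactants: 20 (S)-3-methylpent-4-en-1-ol
Product: 21 (S)-3-methylpent-4-enal
Conditions: Dess–Martin periodinane, NaHCO3, CH2Cl2, 0 °C
Reagents that add atoms: none
Why: Mild oxidation gives the volatile aldehyde, which is used at once as a solution.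

Step 16
Reactants: 10 trimethylsilyl enol ether; 15 (S)-4-isopropyl-2-methylcyclopent-2-en-1-one; 21 (S)-3-methylpent-4-enal
Product: 24 aldol (ring D ketone carrying both side chains), via Michael enol silane 22 (not isolated), via silylated aldol 23 (not isolated)
Conditions: Ph3CSbCl6 (cat.), CH2Cl2, −78 °C (10 + 15); then 21, −78 to −45 °C; then 1 M HCl, THF, 0 °C
Reagents that add atoms: none
Why: Trityl-cation-catalysed tandem Mukaiyama–Michael/Mukaiyama aldol reaction, in which the enol silane adds to C24 anti to the C20 isopropyl group and the resulting tetrasubstituted enol silane adds to the aldehyde anti to the new C25 chain, sets C24 and the quaternary C15 (both C14 carbinol epimers are used).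

Step 17
Reactants: 24 aldol
Product: 25 triketone
Conditions: Dess–Martin periodinane, NaHCO3, CH2Cl2, rt
Reagents that add atoms: none
Why: Oxidation of the C14 carbinol gives the C14 ketone and erases the C14 stereocenter.

Step 18
Reactants: 25 triketone
Product: 26 tricyclic enone (ring C closed)
Conditions: p-TsOH·H2O (cat.), toluene, reflux, Dean–Stark trap
Reagents that add atoms: none
Why: Acid-catalysed intramolecular aldol condensation (the cyclodehydration half of a Robinson annulation), in which the C13 enol of the C14 ketone attacks the C26 ketone, is the only pairing that gives a six-membered ring and closes ring C as the C13=C26 enone, acid being chosen to avoid retro-Claisen cleavage of the non-enolisable 1,3-diketone.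

Step 19
Reactants: 26 tricyclic enone
Product: 28 tetracyclic 6-7-6-5 enone, via cycloheptadiene 27 (not isolated)
Conditions: second-generation Grubbs catalyst (H2IMes)(PCy3)Cl2Ru=CHPh (cat.), CH2Cl2, 40 °C; then H2 (5 bar), MeOH, 50 °C
Reagents that add atoms: none
Why: Ring-closing metathesis of the two vinyl groups closes ring B′ around the cis C13=C26 bond, and the ruthenium hydride formed under H2 hydrogenates the new disubstituted C9=C10 alkene but not the tetrasubstituted enone.

Step 20
Reactants: 28 tetracyclic enone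
Product: 29 C17 alcohol
Conditions: NaBH4, MeOH/CH2Cl2, −40 °C
Reagents that add atoms: none
Why: The cyclopentanone is reduced much faster than the hindered tetrasubstituted enone, and hydride attack on C17 from the face opposite the angular C16 methyl gives the alcohol cis to C16, as in 17-keto steroids.

Step 21
Reactants: 29 C17 alcohol
Product: 30 C17 triisopropylsilyl ether
Conditions: TIPSOTf, 2,6-lutidine, CH2Cl2, 0 °C to rt
Reagents that add atoms: triisopropylsilyl triflate, CC(C)[Si](OS(=O)(=O)C(F)(F)F)(C(C)C)C(C)C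
Why: Silylation protects the C17 alcohol with a group that survives acidic fluoride, dissolving metal and solvolysis.

Step 22
Reactants: 30 C17 triisopropylsilyl ether
Product: 32 enol acetate, via lithium enolate 31 (not isolated)
Conditions: Li, NH3(l), THF, t-BuOH (1 equiv), −78 °C; evaporate NH3; Ac2O, THF, −78 to 0 °C
Reagents that add atoms: acetic anhydride, CC(=O)OC(C)=O
Why: Dissolving-metal reduction of the enone with axial protonation at C26 on the face of H24 (ring C is locked by its trans fusion to ring D, so C2 ends equatorial) sets C26, and O-acetylation of the enolate masks C14 for the second reduction.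

Step 23
Reactants: 32 enol acetate
Product: 33 C3 alcohol
Conditions: HF·pyridine, pyridine, THF, rt
Reagents that add atoms: none
Why: The secondary tert-butyldimethylsilyl ether at C3 is cleaved selectively because the triisopropylsilyl ether is far more stable to acidic fluoride.

Step 24
Reactants: 33 C3 alcohol
Product: 34 C3 ketone
Conditions: Dess–Martin periodinane, NaHCO3, CH2Cl2, rt
Reagents that add atoms: none
Why: Neutral oxidation removes the C3 configuration set in step 2, which is the wrong one for the rearrangement.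

Step 25
Reactants: 34 C3 ketone
Product: 35 hydroxy ketone
Conditions: Li, NH3(l), THF, t-BuOH (3 equiv), −78 to −33 °C; solid NH4Cl
Reagents that add atoms: none
Why: In this dissolving-metal reduction the enol acetate is first cleaved to the lithium enolate, which shields C14, while the C3 ketone is reduced to the thermodynamically favoured equatorial alcohol (cis to C1, trans to C26), and protonation at C13 on quench gives the trans-fused C14 ketone.

Step 26
Reactants: 35 hydroxy ketone
Product: 36 C3 mesylate
Conditions: MsCl, Et3N, CH2Cl2, −10 °C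
Reagents that add atoms: methanesulfonyl chloride, CS(=O)(=O)Cl
Why: Sulfonylation through sulfene converts the hindered equatorial alcohol into the mesylate with retention at C3.

Step 27
Reactants: 36 C3 mesylate
Product: 37 rearranged ketone with the 5-8-6-5 skeleton
Conditions: KOAc, AcOH, 70 °C
Reagents that add atoms: none
Why: Ionisation of the equatorial C3 mesylate is assisted by the antiperiplanar C2–C8 ring-fusion bond, so C8 shifts from C2 to C3 (Wagner–Meerwein 1,2-alkyl shift) and the tertiary C2 cation then loses the C3 proton to give the C2=C3 alkene. The closest known reaction type is the buffered solvolysis of equatorial 10-methyl-1-decalyl sulfonates to hydroazulenes (eudesmane-to-guaiane rearrangement), and the 6-7 to 5-8 change costs no more ring strain than that 6-6 to 5-7 case. Ring A (C3, C4, C5, C6, C8) is closed by this ring contraction, the new C3–C8 bond forming as C2–C8 breaks, while ring B′ grows by one atom to ring B. No new stereocenter arises, since C8 migrates with retention and C3 becomes sp2, and the alkene geometry (C1 cis to C4) is fixed because ring B cannot hold a trans double bond. The step needs migration of the ring bond and not of the C1 methyl group, which the chair with equatorial mesylate, axial C1 and equatorial C26 secures (only C2–C8 is antiperiplanar to the C–O bond), and it needs loss of H3 over H26 or a methyl proton, the Zaitsev outcome that leads to the alkylidenecyclopentane. The C14 ketone is kept until after this step so that H26 is not allylic and no C13=C14 π bond can capture the C2 cation.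

Step 28
Reactants: 37 rearranged ketone
Product: 38 C13=C14 enol triflate
Conditions: KN(SiMe3)2, THF, −78 °C; PhNTf2, −78 to 0 °C
Reagents that add atoms: N-phenylbis(trifluoromethanesulfonimide), O=S(=O)(N(c1ccccc1)S(=O)(=O)C(F)(F)F)C(F)(F)F
Why: The C14 ketone can enolise only toward C13 because C15 is quaternary, so O-triflation gives the C13=C14 enol triflate regiospecifically.

Step 29
Reactants: 38 enol triflate
Product: 39 17-O-triisopropylsilyl aspergilol C
Conditions: Pd(OAc)2 (cat.), PPh3, HCO2H, n-Bu3N, DMF, 60 °C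
Reagents that add atoms: none
Why: Palladium-catalysed formate reduction of the enol triflate (oxidative addition, formate exchange, decarboxylation, reductive elimination) replaces the triflate by hydrogen and leaves the C13=C14 alkene in place.

Step 30
Reactants: 39 17-O-triisopropylsilyl aspergilol C
Product: 40 aspergilol C
Conditions: Bu4NF, THF, 50 °C
Reagents that add atoms: none
Why: Fluoride cleaves the silyl ether and frees the C17 alcohol without touching the two alkenes.

**Compound list**

1 | (E)-pent-2-enal | CC/C=C/C=O | starting material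
2 | (1E,3E)-1-(tert-butyldimethylsilyloxy)penta-1,3-diene | C/C=C/C=C/O[Si](C)(C)C(C)(C)C | intermediate
3 | (5S)-5-[(1S,2R,5S)-menthyloxy]furan-2(5H)-one | O=C1O[C@H](O[C@H]2C[C@@H](C)CC[C@@H]2C(C)C)C=C1 | starting material
4 | Diels–Alder adduct: cis-fused cyclohexene lactone acetal (lactone C=O is C26 on C2; menthyl acetal carbon is C9 on C8; 3-OTBS; C4=C5; 6-methyl; C26, C9, O-3 and C7 on one face; menthyloxy trans to the C8–C6 bond) | O=C1O[C@H](O[C@H]3C[C@@H](C)CC[C@@H]3C(C)C)[C@H]2[C@@H](C)C=C[C@@H](O[Si](C)(C)C(C)(C)C)[C@@H]12 | intermediate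
5 | dihydro adduct (C4–C5 saturated) | O=C1O[C@H](O[C@H]3C[C@@H](C)CC[C@@H]3C(C)C)[C@H]2[C@@H](C)CC[C@@H](O[Si](C)(C)C(C)(C)C)[C@@H]12 | intermediate
6 | C2-methylated lactone acetal (C1 trans to O-3; cis ring fusion) | O=C1O[C@H](O[C@H]3C[C@@H](C)CC[C@@H]3C(C)C)[C@H]2[C@@H](C)CC[C@@H](O[Si](C)(C)C(C)(C)C)[C@@]12C | intermediate
7 | aldehyde Weinreb amide (C9 aldehyde on C8 cis to the C26 N-methoxy-N-methylamide on C2) | O=C[C@H]1[C@@H](C)CC[C@@H](O[Si](C)(C)C(C)(C)C)[C@@]1(C)C(=O)N(C)OC | intermediate
8 | vinyl Weinreb amide (C8 vinyl) | C=C[C@H]1[C@@H](C)CC[C@@H](O[Si](C)(C)C(C)(C)C)[C@@]1(C)C(=O)N(C)OC | intermediate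
9 | methyl ketone of ring A′ (C2: methyl C1 and acetyl C26/C25; 3-OTBS; 6-methyl; 8-vinyl; acetyl, OTBS, C7 and vinyl cis, C1 trans to them) | C=C[C@H]1[C@@H](C)CC[C@@H](O[Si](C)(C)C(C)(C)C)[C@@]1(C)C(C)=O | intermediate
10 | trimethylsilyl enol ether of 9 (C26=C25H2) | C=C[C@H]1[C@@H](C)CC[C@@H](O[Si](C)(C)C(C)(C)C)[C@@]1(C)C(=C)O[Si](C)(C)C | intermediate
11 | (R)-4-(tert-butyldimethylsilyloxy)cyclopent-2-en-1-one | O=C1C=C[C@H](O[Si](C)(C)C(C)(C)C)C1 | starting material
12 | (3S,4R)-3-isopropyl-4-(tert-butyldimethylsilyloxy)cyclopentan-1-one | O=C1C[C@@H](C(C)C)[C@H](O[Si](C)(C)C(C)(C)C)C1 | intermediate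
13 | (S)-4-isopropylcyclopent-2-en-1-one | O=C1C=C[C@H](C(C)C)C1 | intermediate
14 | (S)-2-iodo-4-isopropylcyclopent-2-en-1-one | O=C1C(I)=C[C@H](C(C)C)C1 | intermediate
15 | (S)-4-isopropyl-2-methylcyclopent-2-en-1-one | O=C1C(C)=C[C@H](C(C)C)C1 | intermediate
16 | 4-benzyloxazolidin-2-one (one enantiomer; hand of the auxiliary not drawn in 16, 18 and 19) | O=C1NC(Cc2ccccc2)CO1 | starting material
17 | (E)-but-2-enoyl chloride | C/C=C/C(=O)Cl | starting material
18 | 4-benzyl-3-[(E)-but-2-enoyl]oxazolidin-2-one | C/C=C/C(=O)N1C(Cc2ccccc2)COC1=O | intermediate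
19 | 4-benzyl-3-[(S)-3-methylpent-4-enoyl]oxazolidin-2-one | C=C[C@@H](C)CC(=O)N1C(Cc2ccccc2)COC1=O | intermediate
20 | (S)-3-methylpent-4-en-1-ol | C=C[C@@H](C)CCO | intermediate
21 | (S)-3-methylpent-4-enal | C=C[C@@H](C)CC=O | intermediate
22 | Michael adduct as trimethylsilyl enol ether (C24–C25 bond formed; C15=C17 enol silane; C25 trans to the C20 isopropyl group) | CC1=C(O[Si](C)(C)C)C[C@@H](C(C)C)[C@@H]1CC(=O)[C@]2(C)[C@H](O[Si](C)(C)C(C)(C)C)CC[C@H](C)[C@@H]2C=C | intermediate
23 | O-trimethylsilyl aldol (both C14 epimers) | C=C[C@@H](C)CC(O[Si](C)(C)C)[C@@]1(C)C(=O)C[C@@H](C(C)C)[C@@H]1CC(=O)[C@]2(C)[C@H](O[Si](C)(C)C(C)(C)C)CC[C@H](C)[C@@H]2C=C | intermediate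
24 | aldol: ring D ketone with quaternary C15 (C16 methyl, C14 carbinol chain) and C24 chain CH2C(=O)–ring A′; C25 trans to isopropyl and to C14; both C14 epimers | C=C[C@@H](C)CC(O)[C@@]1(C)C(=O)C[C@@H](C(C)C)[C@@H]1CC(=O)[C@]2(C)[C@H](O[Si](C)(C)C(C)(C)C)CC[C@H](C)[C@@H]2C=C | intermediate
25 | triketone (C14, C17 and C26 ketones) | C=C[C@@H](C)CC(=O)[C@@]1(C)C(=O)C[C@@H](C(C)C)[C@@H]1CC(=O)[C@]2(C)[C@H](O[Si](C)(C)C(C)(C)C)CC[C@H](C)[C@@H]2C=C | intermediate
26 | tricyclic enone: ring C closed as the C14(=O)–C13=C26 enone trans-fused to ring D; C26 carries ring A′, C13 the (R)-but-3-en-2-yl group | C=C[C@H]1[C@@H](C)CC[C@@H](O[Si](C)(C)C(C)(C)C)[C@@]1(C)C2=C([C@H](C)C=C)C(=O)[C@@]3(C)C(=O)C[C@@H](C(C)C)[C@@H]3C2 | intermediate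
27 | cycloheptadiene from ring-closing metathesis (C9=C10) | C[C@@]12[C@H](O[Si](C)(C)C(C)(C)C)CC[C@H](C)[C@@H]1C=C[C@@H](C)C1=C2C[C@H]2[C@H](C(C)C)CC(=O)[C@]2(C)C1=O | intermediate
28 | tetracyclic 6-7-6-5 enone (rings A′, B′, C, D; C13=C26 enone; C17 ketone; 3-OTBS) | C[C@@]12[C@H](O[Si](C)(C)C(C)(C)C)CC[C@H](C)[C@@H]1CC[C@@H](C)C1=C2C[C@H]2[C@H](C(C)C)CC(=O)[C@]2(C)C1=O | intermediate
29 | C17 alcohol (OH cis to C16) | C[C@@]12[C@H](O[Si](C)(C)C(C)(C)C)CC[C@H](C)[C@@H]1CC[C@@H](C)C1=C2C[C@H]2[C@H](C(C)C)C[C@@H](O)[C@]2(C)C1=O | intermediate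
30 | C17 triisopropylsilyl ether | C[C@@]12[C@H](O[Si](C)(C)C(C)(C)C)CC[C@H](C)[C@@H]1CC[C@@H](C)C1=C2C[C@H]2[C@H](C(C)C)C[C@@H](O[Si](C(C)C)(C(C)C)C(C)C)[C@]2(C)C1=O | intermediate
31 | lithium enolate (C13=C14–OLi; H26 cis to H24) | C[C@@]12[C@H](O[Si](C)(C)C(C)(C)C)CC[C@H](C)[C@@H]1CC[C@@H](C)C1=C(O[Li])[C@@]3(C)[C@H](O[Si](C(C)C)(C(C)C)C(C)C)C[C@@H](C(C)C)[C@@H]3C[C@@H]12 | intermediate
32 | enol acetate (C13=C14–OAc) | C[C@@]12[C@H](O[Si](C)(C)C(C)(C)C)CC[C@H](C)[C@@H]1CC[C@@H](C)C1=C(OC(C)=O)[C@@]3(C)[C@H](O[Si](C(C)C)(C(C)C)C(C)C)C[C@@H](C(C)C)[C@@H]3C[C@@H]12 | intermediate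
33 | C3 alcohol (OH cis to C26) | C[C@@]12[C@H](O)CC[C@H](C)[C@@H]1CC[C@@H](C)C1=C(OC(C)=O)[C@@]3(C)[C@H](O[Si](C(C)C)(C(C)C)C(C)C)C[C@@H](C(C)C)[C@@H]3C[C@@H]12 | intermediate
34 | C3 ketone | C[C@@]12C(=O)CC[C@H](C)[C@@H]1CC[C@@H](C)C1=C(OC(C)=O)[C@@]3(C)[C@H](O[Si](C(C)C)(C(C)C)C(C)C)C[C@@H](C(C)C)[C@@H]3C[C@@H]12 | intermediate
35 | hydroxy ketone (C3–OH equatorial, cis to C1 and trans to C26; C14 ketone; H13 trans to H26) | C[C@@]12[C@@H](O)CC[C@H](C)[C@@H]1CC[C@@H](C)[C@H]1C(=O)[C@@]3(C)[C@H](O[Si](C(C)C)(C(C)C)C(C)C)C[C@@H](C(C)C)[C@@H]3C[C@@H]12 | intermediate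
36 | C3 mesylate | C[C@@]12[C@@H](OS(C)(=O)=O)CC[C@H](C)[C@@H]1CC[C@@H](C)[C@H]1C(=O)[C@@]3(C)[C@H](O[Si](C(C)C)(C(C)C)C(C)C)C[C@@H](C(C)C)[C@@H]3C[C@@H]12 | intermediate
37 | rearranged ketone with the 5-8-6-5 skeleton (C2=C3 alkene, C14 ketone, 17-OTIPS) | C/C1=C2\CC[C@H](C)[C@@H]2CC[C@@H](C)[C@H]2C(=O)[C@@]3(C)[C@H](O[Si](C(C)C)(C(C)C)C(C)C)C[C@@H](C(C)C)[C@@H]3C[C@@H]21 | intermediate
38 | C13=C14 enol triflate | C/C1=C2\CC[C@H](C)[C@@H]2CC[C@@H](C)C2=C(OS(=O)(=O)C(F)(F)F)[C@@]3(C)[C@H](O[Si](C(C)C)(C(C)C)C(C)C)C[C@@H](C(C)C)[C@@H]3C[C@@H]21 | intermediate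
39 | 17-O-triisopropylsilyl aspergilol C | C/C1=C2\CC[C@H](C)[C@@H]2CC[C@@H](C)C2=C[C@@]3(C)[C@H](O[Si](C(C)C)(C(C)C)C(C)C)C[C@@H](C(C)C)[C@@H]3C[C@@H]21 | intermediate
40 | aspergilol C | C/C1=C2\CC[C@H](C)[C@@H]2CC[C@@H](C)C2=C[C@@]3(C)[C@H](O)C[C@@H](C(C)C)[C@@H]3C[C@@H]21 | target

**Totals.** Total step count: 30. Longest linear sequence: 23 steps (steps 1–8, then 16–30).

**Steps most likely to fail**

Step 27 (key step). The tertiary C2 cation may lose its proton in the wrong direction (toward C26 or the C1 methyl group) or be captured by acetate, so that regiocontrol of the new alkene is lost. The fallback sets out from 36 and separates the skeletal change from alkene formation. Hydrolytic solvolysis (CaCO3, acetone/H2O, 60 °C) lets water trap the rearranged cation as the rearranged tertiary alcohol F1 (both C2 epimers), one constitution whatever the elimination preference. F1 is then dehydrated under equilibrating conditions (catalytic I2 or p-TsOH, benzene, 40 °C), which lead to the most stable alkylidenecyclopentane, and the route is rejoined at 37.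

Step 18. Under equilibrating acid the non-enolisable C14/C17 1,3-diketone may undergo retro-Claisen cleavage, or the hindered C26 ketone may fail to accept the enol. The fallback sets out from 25 and uses a kinetically controlled, stepwise aldol. Soft enolisation with TiCl4 and i-Pr2NEt (CH2Cl2, −78 °C) drives a titanium aldol to the ring C aldol F2 without Brønsted acid or alkoxide. Separate dehydration with Burgess reagent (benzene, 50 °C) then gives 26.

Step 16. The second stage may fail: the tetrasubstituted enol silane may not add to the aldehyde to build the quaternary C15, or may be protodesilylated first. The fallback sets out from 19 and 22 and brings in C14 by acylation instead of aldol addition. Imide 19 is cleaved (LiOH, H2O2, THF/H2O) to (S)-3-methylpent-4-enoic acid F3, which SOCl2 converts into (S)-3-methylpent-4-enoyl chloride F4. The Michael stage of step 16 is run alone and enol silane 22 is isolated. ZnCl2-promoted C-acylation of 22 with F4 (CH2Cl2/Et2O, 0 °C) gives triketone 25 directly, so the route is rejoined at 25 and step 17 is not needed.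

**Further compounds**

F1 | step 27 | rearranged tertiary alcohol (5-8-6-5 skeleton, C2–OH, both C2 epimers) | CC1(O)[C@H]2CC[C@H](C)[C@@H]2CC[C@@H](C)[C@H]2C(=O)[C@@]3(C)[C@H](O[Si](C(C)C)(C(C)C)C(C)C)C[C@@H](C(C)C)[C@@H]3C[C@@H]21
F2 | step 18 | ring C aldol (C26 tertiary alcohol, C13 and C26 as formed) | C=C[C@H]1[C@@H](C)CC[C@@H](O[Si](C)(C)C(C)(C)C)[C@@]1(C)C2(O)C([C@H](C)C=C)C(=O)[C@@]3(C)C(=O)C[C@@H](C(C)C)[C@@H]3C2
F3 | step 16 | (S)-3-methylpent-4-enoic acid | C=C[C@@H](C)CC(=O)O
F4 | step 16 | (S)-3-methylpent-4-enoyl chloride | C=C[C@@H](C)CC(=O)Cl
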